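Two constants carry this flask if we treat it as a consecutive pair: k, which makes intermediate from substrate, and L, a pseudo-first-order constant that removes intermediate with partner held at its charge.

all flasks: substrate 0.10 M
- theta: partner 0.55 equiv; run made earlier
- zeta: partner 2.2 equiv; run made earlier
- flask: partner 1.10 equiv; time 80 min

| run | time / min | intermediate / % | target / % |
|---|---|---|---|
| theta | 1.00 | 61.9 | 3.8 |
| theta | 2.50 | 63.7 | 6.6 |
| theta | 6.00 | 34.0 | 4.0 |
| theta | 15.0 | 6.5 | 3.1 |
| theta | 40.0 | 0 | 2.8 |
| theta | 90.0 | 0.1 | 2.7 |
| zeta | 1.00 | 51.2 | 13.6 |
| zeta | 2.50 | 39.2 | 27.7 |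
| zeta | 6.00 | 9.7 | 21.4 |
| zeta | 15.0 | 0 | 14.1 |
| zeta | 40.0 | 0 | 13.0 |
| zeta | 90.0 | 0 | 13.1 |

(each reading ± 0.3 percentage points)

- a reading or a percentage of target counts all its forms, free or not

1. the moment within 80 min at which there is most intermediate
2. the amount of intermediate, in percent of the substrate charged, at that time
3. earliest time at which at least nineteen twentieths of that best amount are there, in min
4. latest time at which they still are, in min

With s and i as fractions of the substrate charged and ρ = L/k, the closed form gives:

ds/dt = −k s, di/dt = k s − L i
peak: k s = L i
t* = ln(k/L)/(k − L), i* = ρ^(ρ/(1 − ρ))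
band asked for: t* ± sqrt(1/(10 k L))

In theta, intermediate falls from 34.0 % to 6.5 % while target does not rise, and we read that decay, 0.184 min⁻¹, as the loss without partner. Intermediate plus target in theta at 1.00 min come to 65.7 %, but this is not the whole conversion, since what has left intermediate by that loss stands in neither column. Taking the mean intermediate up to that time as 0.5 of its reading, we add 5.7 percentage points, so about 71.4 % is converted and k is about 1.25 min⁻¹. In zeta, the decay from 2.50 min to 6.00 min gives 0.399 min⁻¹.

A line through these two values placed at the charged equivalents gives 0.256 min⁻¹ for the flask. That is the weak link, since we took the theta decay to be free of partner. Anchoring the line at zero partner instead gives L = 0.291 min⁻¹.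

Then 0.233 is our loss-to-making ratio. It gives i* = 64.3 % at 1.52 min, with a half-width of 0.524 min.

The forecast puts the peak at 63.4 % and 1.5 min, earlier than ours, with the band from 1.05 min to 2.15 min: “a peak near 1.5 min of about 63.5%”.

The flask gives 61.4 % at 1.46 min, with the band from 1.01 min to 2.07 min, so our peak time ran late.

    substrate → intermediate (k = 0.0210 s⁻¹)
    partner + intermediate → target (k = 0.0360 L mol⁻¹ s⁻¹)
    target ⇌ isomer of the product (K = 17.0, k = 0.0300 s⁻¹)
    partner + target ⇌ idle adduct, settled at all times (K = 20.0 L mol⁻¹)
    intermediate → decomposed reagent (k = 0.00220 s⁻¹)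

Substrate at that moment stands at 15.8 %, and the peak condition s = ρ i predicts 14.3 %.

For the neighbour with 0.060 M of substrate, we scale the partner term of L by the concentration. That gives ρ = 0.198 and i* = 67.0 %. The computed flask gives 66.0 %.

Readings and results are calculated with constants of no real substance, and the scatter is random.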